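**Retrosynthetic overview** (azulene numbering: ring A, five-membered, C1–C2–C3–C3a–C8a; ring B, seven-membered, C3a–C4–C5=C6–C7–C8–C8a)

1. The C4 anisate comes last: acylation of a C4 alcohol whose configuration is set by a reduction of the C4 enone directed by the C3 hydroxyl; the C7 hydroxyl travels as a TBS ether.
2. Key disconnection: bonds C8a–C1 and C2–C3 of ring A, made together by a hydrogen-atom-transfer Giese addition/aldol annulation of a monocyclic cycloheptenyl ketone with acrolein; the formyl group left on C2 is removed by decarbonylation.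
3. Enabling feature: in ring A the methyl-bearing quaternary C8a and the isopropyl carbinol C3 flank the ring-fusion CH (C3a), and the other two ring atoms, C1 and C2, are bare methylenes. C8a(=CH2)–C3a(H)–C3(=O)i-Pr is therefore a β,γ-unsaturated ketone (angular methyl = methylidene plus one hydrogen; carbinol = ketone), and C1–C2 is the β,α pair of an enal.
4. The cycloheptene comes from ring-closing metathesis at C5=C6 of an acyclic triene; this from a syn boron aldol (bond C3a–C4) of a β,γ-unsaturated isopropyl ketone with acrolein; the ketone from acylation of an allylsilane made by asymmetric allylboration of methacrolein (C7).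
5. Ring order: ring B first (step 5), ring A second (step 7).

Key step: step 7

Assumption: the two bis(isopinocampheyl)boron reagents (Ipc = isopinocampheyl) are taken to follow the usual models (Re-face allylation of the enal by the (−)-α-pinene-derived allylborane in step 1; Si-face attack on acrolein by the (+)-α-pinene-derived (Z)-enol borinate in step 4); if either sense is reversed, the antipodal borane is used.

Step 1
Reactants: 1 [2-(chloromethyl)prop-2-en-1-yl](trimethyl)silane; 2 methacrolein
Product: 6 (3R)-2-methyl-5-[(trimethylsilyl)methyl]hexa-1,5-dien-3-ol, via allylmagnesium chloride 3 (not isolated), via allylbis(isopinocampheyl)borane 4 (not isolated), via borinate ester 5 (not isolated)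
Conditions: Mg, THF, 0 °C; (+)-Ipc2BOMe, Et2O, −78 °C to rt; 2, −78 °C; then NaOH, H2O2
Reagents that add atoms: none
Why: Brown asymmetric allylboration, in which the 2-substituted allylborane adds 1,2 to the enal through a chair six-membered transition state and the isopinocampheyl groups direct attack to the Re face, which should set the (3R) carbinol that becomes C7.

Step 2
Reactants: 6
Product: 7 tert-butyl(dimethyl){[(3R)-2-methyl-5-[(trimethylsilyl)methyl]hexa-1,5-dien-3-yl]oxy}silane
Conditions: TBSCl, imidazole, DMF, rt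
Reagents that add atoms: tert-butyldimethylsilyl chloride, CC(C)(C)[Si](C)(C)Cl
Why: Standard silylation of a secondary allylic alcohol, which masks the hydroxyl through the Lewis-acid, enolate, metathesis and radical steps and touches no stereocenter.

Step 3
Reactants: 7; 8 2-methylpropanoyl chloride
Product: 9 (7R)-7-{[tert-butyl(dimethyl)silyl]oxy}-2,8-dimethyl-5-methylidenenon-8-en-3-one
Conditions: TiCl4, CH2Cl2, −78 °C
Reagents that add atoms: none
Why: Lewis-acid-mediated acylation of an allylsilane (SE2′), in which the acylium ion attacks the CH2 terminus and loss of the silyl group re-forms the 1,1-disubstituted alkene one carbon over, so the β,γ-unsaturated ketone should form directly, a cold quench keeping it out of conjugation.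

Step 4
Reactants: 9; 10 acrolein
Product: 13 (4S,5R)-4-[(4R)-4-{[tert-butyl(dimethyl)silyl]oxy}-5-methylhexa-1,5-dien-2-yl]-5-hydroxy-2-methylhept-6-en-3-one, via enol borinate 11 (not isolated), via boron aldolate 12 (not isolated)
Conditions: (−)-Ipc2BOTf (from (−)-Ipc2BH and TfOH), i-Pr2NEt, CH2Cl2, −78 °C; 10, −78 to −20 °C; then H2O2, pH 7 buffer, MeOH
Reagents that add atoms: none
Why: Paterson boron aldol reaction, in which the boron triflate and hindered amine enolise the more acidic allylic CH2 (not the isopropyl methine) to the (Z)-enol borinate, which adds to acrolein through a chair Zimmerman–Traxler transition state (syn) with the isopinocampheyl ligands selecting the Si face of the aldehyde, which should set C3a (4S) and the temporary C4 center (5R).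

Step 5
Reactants: 13
Product: 14 1-[(1S,2R,5R)-5-{[tert-butyl(dimethyl)silyl]oxy}-2-hydroxy-4-methyl-7-methylidenecyclohept-3-en-1-yl]-2-methylpropan-1-one
Conditions: second-generation Grubbs catalyst RuCl2(=CHPh)(PCy3)(H2IMes) (5 mol %), 1,4-benzoquinone (10 mol %), PhMe, 80 °C
Reagents that add atoms: none
Why: Ring-closing metathesis, initiated at the vinyl group (helped by the free allylic hydroxyl) and closed onto the isopropenyl group to give the trisubstituted cycloheptene; the other 1,1-disubstituted alkene could only close a four-membered ring and should stay, and no stereocenter is touched.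

Step 6
Reactants: 14
Product: 15 1-[(1S,2R,5R)-5-{[tert-butyl(dimethyl)silyl]oxy}-4-methyl-7-methylidene-2-[(triethylsilyl)oxy]cyclohept-3-en-1-yl]-2-methylpropan-1-one
Conditions: TESCl, imidazole, DMF, 0 °C
Reagents that add atoms: chlorotriethylsilane, CC[Si](CC)(CC)Cl
Why: Mild silylation of the β-hydroxy ketone, which keeps this hydroxyl from forming a lactol with the aldehyde made in step 7 and adds a second substituent to the face already shielded by the acyl group.

Step 7
Reactants: 15; 10 acrolein
Product: 16 (2S,3R,3aS,4R,7R,8aR)-7-{[tert-butyl(dimethyl)silyl]oxy}-3-hydroxy-6,8a-dimethyl-3-(propan-2-yl)-4-[(triethylsilyl)oxy]-1,2,3,3a,4,7,8,8a-octahydroazulene-2-carbaldehyde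
Conditions: Fe(acac)3 (30 mol %), PhSiH3 (2.5 equiv), 10 (3 equiv), EtOH/THF, rt
Reagents that add atoms: none
Why: A trivalent iron hydride formed from Fe(acac)3 and PhSiH3 transfers a hydrogen atom to the CH2 terminus of the exocyclic 1,1-disubstituted alkene, the tertiary radical adds to acrolein (bond C8a–C1), the α-formyl radical is reduced by divalent iron to an iron enolate, and the enolate adds to the isopropyl ketone (bond C2–C3). The closest known reaction type is the hydrogen-atom-transfer-initiated Giese addition/aldol annulation of alkenyl ketones with enals (radical–polar crossover annulation), with the aldol cycloreduction of keto enones as precedent for five-membered closure. Ring A closes by a 5-(enolexo)-exo-trig aldol addition. C8a is set by substrate control: the cycloheptyl radical should be attacked on the face opposite to the vicinal isobutyryl group and the cis triethylsilyloxy group, so the two-carbon chain ends up trans to the acyl carbon (trans ring fusion) and the new methyl group cis to it. C3 is set in the reversible aldol closure, which should place the isopropyl group away from the angular methyl and from C4 and so leave the hydroxyl cis to the angular methyl; C2 is expected cis to that hydroxyl through the chelated enolate, and either C2 epimer converges in step 8. The step needs selection between two alkenes, between ketone and excess acrolein as the enolate acceptor, and between the two faces of the radical; these are secured by the substitution pattern (1,1-disubstituted beats the trisubstituted ring alkene flanked by two silyloxy carbons), by the intramolecularity of the aldol, and by the two substituents on one face next to the radical.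

Step 8
Reactants: 16
Product: 17 (3R,3aS,4R,7R,8aR)-7-{[tert-butyl(dimethyl)silyl]oxy}-6,8a-dimethyl-3-(propan-2-yl)-4-[(triethylsilyl)oxy]-1,2,3,3a,4,7,8,8a-octahydroazulen-3-ol
Conditions: RhCl(PPh3)3 (1.2 equiv), PhMe, 110 °C
Reagents that add atoms: none
Why: Tsuji–Wilkinson decarbonylation, in which the formyl C–H bond adds oxidatively to monovalent rhodium, CO is extruded and C–H reductive elimination leaves the C2 methylene, so the activating group of the annulation should be removed without touching the neighbouring stereocenters.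

Step 9
Reactants: 17
Product: 18 (3R,3aS,4R,7R,8aR)-7-{[tert-butyl(dimethyl)silyl]oxy}-6,8a-dimethyl-3-(propan-2-yl)-1,2,3,3a,4,7,8,8a-octahydroazulene-3,4-diol
Conditions: PPTS (cat.), MeOH/CH2Cl2, 0 °C
Reagents that add atoms: none
Why: Acid-catalysed methanolysis should cleave the triethylsilyl ether selectively, because the tert-butyldimethylsilyl ether is far slower under these conditions.

Step 10
Reactants: 18
Product: 19 (3R,3aR,7R,8aR)-7-{[tert-butyl(dimethyl)silyl]oxy}-3-hydroxy-6,8a-dimethyl-3-(propan-2-yl)-2,3,3a,7,8,8a-hexahydroazulen-4(1H)-one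
Conditions: Dess–Martin periodinane, CH2Cl2, 0 °C to rt
Reagents that add atoms: none
Why: Dess–Martin oxidation of the secondary allylic alcohol to the enone under neutral conditions (tertiary alcohol and silyl ether inert, ring-fusion CH not epimerised), which erases the C4 center that served only as a control element.

Step 11
Reactants: 19
Product: 20 (3R,3aS,4S,7R,8aR)-7-{[tert-butyl(dimethyl)silyl]oxy}-6,8a-dimethyl-3-(propan-2-yl)-1,2,3,3a,4,7,8,8a-octahydroazulene-3,4-diol
Conditions: Me4NBH(OAc)3, MeCN/AcOH, −30 °C
Reagents that add atoms: none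
Why: Evans–Saksena hydroxyl-directed reduction, in which the tertiary C3 hydroxyl binds boron and delivers hydride 1,2 to the C4 carbonyl through a six-membered chair on the face where that hydroxyl sits, so the new hydroxyl should come out anti to it (4S), as in the target.

Step 12
Reactants: 20; 21 4-methoxybenzoyl chloride
Product: 22 (3R,3aS,4S,7R,8aR)-7-{[tert-butyl(dimethyl)silyl]oxy}-3-hydroxy-6,8a-dimethyl-3-(propan-2-yl)-1,2,3,3a,4,7,8,8a-octahydroazulen-4-yl 4-methoxybenzoate
Conditions: Et3N, DMAP (cat.), CH2Cl2, 0 °C to rt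
Reagents that add atoms: none
Why: DMAP-catalysed acylation should take the secondary allylic hydroxyl only, since the tertiary hydroxyl is too hindered and C7 is still silylated.

Step 13
Reactants: 22
Product: 23 (3R,3aS,4S,7R,8aR)-3,7-dihydroxy-6,8a-dimethyl-3-(propan-2-yl)-1,2,3,3a,4,7,8,8a-octahydroazulen-4-yl 4-methoxybenzoate (CNP0251753.2)
Conditions: HF·pyridine, THF/pyridine, 0 °C to rt
Reagents that add atoms: none
Why: Buffered fluoride desilylation should free the C7 hydroxyl without the basic alkoxide that could cleave or shift the anisate.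

**Compound list**

1 | [2-(chloromethyl)prop-2-en-1-yl](trimethyl)silane | C[Si](C)(C)CC(=C)CCl | starting material
2 | methacrolein (2-methylprop-2-enal) | CC(=C)C=O | starting material
3 | {2-[(trimethylsilyl)methyl]prop-2-en-1-yl}magnesium chloride | C[Si](C)(C)CC(=C)C[Mg]Cl | intermediate
4 | {2-[(trimethylsilyl)methyl]prop-2-en-1-yl}bis(isopinocampheyl)borane, isopinocampheyl groups from (−)-α-pinene | C=C(C[Si](C)(C)C)CB([C@H]1C[C@H]2C[C@@H]([C@@H]1C)C2(C)C)[C@H]3C[C@H]4C[C@@H]([C@@H]3C)C4(C)C | intermediate
5 | O-bis(isopinocampheyl)boryl ether of alcohol 6 (borinate ester) | C=C(C)[C@H](OB([C@H]1C[C@H]2C[C@@H]([C@@H]1C)C2(C)C)[C@H]3C[C@H]4C[C@@H]([C@@H]3C)C4(C)C)CC(=C)C[Si](C)(C)C | intermediate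
6 | (3R)-2-methyl-5-[(trimethylsilyl)methyl]hexa-1,5-dien-3-ol | C=C(C)[C@H](O)CC(=C)C[Si](C)(C)C | intermediate
7 | tert-butyl(dimethyl){[(3R)-2-methyl-5-[(trimethylsilyl)methyl]hexa-1,5-dien-3-yl]oxy}silane | C=C(C)[C@H](O[Si](C)(C)C(C)(C)C)CC(=C)C[Si](C)(C)C | intermediate
8 | 2-methylpropanoyl chloride (isobutyryl chloride) | CC(C)C(Cl)=O | starting material
9 | (7R)-7-{[tert-butyl(dimethyl)silyl]oxy}-2,8-dimethyl-5-methylidenenon-8-en-3-one | CC(C)C(=O)CC(=C)C[C@@H](O[Si](C)(C)C(C)(C)C)C(C)=C | intermediate
10 | acrolein (prop-2-enal) | C=CC=O | starting material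
11 | (Z)-enol bis(isopinocampheyl)borinate of ketone 9, isopinocampheyl groups from (+)-α-pinene | CC(C)/C(OB([C@@H]1C[C@@H]2C[C@H]([C@H]1C)C2(C)C)[C@@H]3C[C@@H]4C[C@H]([C@H]3C)C4(C)C)=C/C(=C)C[C@@H](O[Si](C)(C)C(C)(C)C)C(C)=C | intermediate
12 | O-bis(isopinocampheyl)boryl ether of aldol 13 (boron aldolate) | O([C@H](C=C)[C@@H](C(=O)C(C)C)C(=C)C[C@@H](O[Si](C)(C)C(C)(C)C)C(C)=C)B([C@@H]1C[C@@H]2C[C@H]([C@H]1C)C2(C)C)[C@@H]3C[C@@H]4C[C@H]([C@H]3C)C4(C)C | intermediate
13 | (4S,5R)-4-[(4R)-4-{[tert-butyl(dimethyl)silyl]oxy}-5-methylhexa-1,5-dien-2-yl]-5-hydroxy-2-methylhept-6-en-3-one | O[C@H](C=C)[C@@H](C(=O)C(C)C)C(=C)C[C@@H](O[Si](C)(C)C(C)(C)C)C(C)=C | intermediate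
14 | 1-[(1S,2R,5R)-5-{[tert-butyl(dimethyl)silyl]oxy}-2-hydroxy-4-methyl-7-methylidenecyclohept-3-en-1-yl]-2-methylpropan-1-one | O[C@@H]1C=C(C)[C@H](O[Si](C)(C)C(C)(C)C)CC(=C)[C@@H]1C(=O)C(C)C | intermediate
15 | 1-[(1S,2R,5R)-5-{[tert-butyl(dimethyl)silyl]oxy}-4-methyl-7-methylidene-2-[(triethylsilyl)oxy]cyclohept-3-en-1-yl]-2-methylpropan-1-one | CC[Si](CC)(CC)O[C@@H]1C=C(C)[C@H](O[Si](C)(C)C(C)(C)C)CC(=C)[C@@H]1C(=O)C(C)C | intermediate
16 | (2S,3R,3aS,4R,7R,8aR)-7-{[tert-butyl(dimethyl)silyl]oxy}-3-hydroxy-6,8a-dimethyl-3-(propan-2-yl)-4-[(triethylsilyl)oxy]-1,2,3,3a,4,7,8,8a-octahydroazulene-2-carbaldehyde | CC[Si](CC)(CC)O[C@@H]2C=C(C)[C@H](O[Si](C)(C)C(C)(C)C)C[C@@]3(C)C[C@H](C=O)[C@@](O)(C(C)C)[C@H]23 | intermediate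
17 | (3R,3aS,4R,7R,8aR)-7-{[tert-butyl(dimethyl)silyl]oxy}-6,8a-dimethyl-3-(propan-2-yl)-4-[(triethylsilyl)oxy]-1,2,3,3a,4,7,8,8a-octahydroazulen-3-ol | CC[Si](CC)(CC)O[C@@H]2C=C(C)[C@H](O[Si](C)(C)C(C)(C)C)C[C@@]3(C)CC[C@@](O)(C(C)C)[C@H]23 | intermediate
18 | (3R,3aS,4R,7R,8aR)-7-{[tert-butyl(dimethyl)silyl]oxy}-6,8a-dimethyl-3-(propan-2-yl)-1,2,3,3a,4,7,8,8a-octahydroazulene-3,4-diol | O[C@@H]2C=C(C)[C@H](O[Si](C)(C)C(C)(C)C)C[C@@]3(C)CC[C@@](O)(C(C)C)[C@H]23 | intermediate
19 | (3R,3aR,7R,8aR)-7-{[tert-butyl(dimethyl)silyl]oxy}-3-hydroxy-6,8a-dimethyl-3-(propan-2-yl)-2,3,3a,7,8,8a-hexahydroazulen-4(1H)-one | O=C2C=C(C)[C@H](O[Si](C)(C)C(C)(C)C)C[C@@]3(C)CC[C@@](O)(C(C)C)[C@H]23 | intermediate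
20 | (3R,3aS,4S,7R,8aR)-7-{[tert-butyl(dimethyl)silyl]oxy}-6,8a-dimethyl-3-(propan-2-yl)-1,2,3,3a,4,7,8,8a-octahydroazulene-3,4-diol | O[C@H]2C=C(C)[C@H](O[Si](C)(C)C(C)(C)C)C[C@@]3(C)CC[C@@](O)(C(C)C)[C@H]23 | intermediate
21 | 4-methoxybenzoyl chloride | COc1ccc(cc1)C(Cl)=O | starting material
22 | (3R,3aS,4S,7R,8aR)-7-{[tert-butyl(dimethyl)silyl]oxy}-3-hydroxy-6,8a-dimethyl-3-(propan-2-yl)-1,2,3,3a,4,7,8,8a-octahydroazulen-4-yl 4-methoxybenzoate | COc1ccc(cc1)C(=O)O[C@H]2C=C(C)[C@H](O[Si](C)(C)C(C)(C)C)C[C@@]3(C)CC[C@@](O)(C(C)C)[C@H]23 | intermediate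
23 | (3R,3aS,4S,7R,8aR)-3,7-dihydroxy-6,8a-dimethyl-3-(propan-2-yl)-1,2,3,3a,4,7,8,8a-octahydroazulen-4-yl 4-methoxybenzoate | COc1ccc(C(=O)O[C@H]2C=C(C)[C@H](O)C[C@@]3(C)CC[C@@](O)(C(C)C)[C@H]23)cc1 | target

**Total step count:** 13. **Longest linear sequence:** 13 steps (1 to 23).

**Steps most likely to fail**

Step 7 (key step). The iron enolate may be protonated by the alcohol before it adds to the hindered isopropyl ketone, or the aldol may revert, so that ring A does not close. Hydrogen-atom transfer may also move the exocyclic alkene into conjugation with the ketone, and facial selectivity at the cycloheptyl radical may erode. The fallback sets out from 15 and separates the two bond formations. The same iron hydride conditions with phenyl vinyl sulfone in place of acrolein (a plain Giese addition that needs no enolate trapping) should give the Giese adduct of 15 carrying a 2-(phenylsulfonyl)ethyl group and a methyl group on the former alkene carbon, F1. LDA (THF, −78 °C) should deprotonate the unhindered sulfonyl CH2 in preference to the two tertiary ketone α-positions, and the carbanion should add to the ketone at low temperature to give the analogue of 17 with a phenylsulfonyl group on C2, F2. Buffered sodium amalgam (Na2HPO4, MeOH, −20 °C) should remove the sulfonyl group. The route is rejoined at 17, so 16 and step 8 are bypassed.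

Step 8. At the temperature of the rhodium-mediated decarbonylation the β-hydroxy aldehyde may open by retro-aldol cleavage, or the alkylrhodium intermediate may eliminate to an alkene. The fallback sets out from 16. Pinnick oxidation (NaClO2, NaH2PO4, 2-methylbut-2-ene, t-BuOH/H2O) should give the carboxylic acid corresponding to aldehyde 16, F3. Hydrodecarboxylation at room temperature under acridinium photoredox catalysis (9-mesityl-10-methylacridinium tetrafluoroborate, PhSSPh, 2,6-lutidine, trifluoroethanol, blue light) should replace the carboxyl group by hydrogen. The route is rejoined at 17.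

Step 5. The ruthenium carbene formed at the vinyl group may fail to engage the hindered isopropenyl group next to the silyl ether, so that intermolecular metathesis (dimers, oligomers) wins. The fallback sets out from 9 and uses a relay. Oxidation of commercial (E)-octa-2,7-dien-1-ol with MnO2 should give (E)-octa-2,7-dienal F4. The aldol reaction of step 4 with F4 in place of acrolein should give the relay substrate F5 (the analogue of 13 with a (1E)-hepta-1,6-dienyl group in place of the vinyl group). The same ruthenium catalyst loads at the unhindered terminal alkene, expels cyclopentene and is thereby placed on C5, from where closure onto the isopropenyl group is intramolecular. The route is rejoined at 14.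

**Further compounds**

F1 | step 7 | Giese adduct of 15 with phenyl vinyl sulfone: 1-{5-[tert-butyl(dimethyl)silyl]oxy-4,7-dimethyl-7-[2-(phenylsulfonyl)ethyl]-2-[(triethylsilyl)oxy]cyclohept-3-en-1-yl}-2-methylpropan-1-one, configuration as in the SMILES | CC[Si](CC)(CC)O[C@@H]1C=C(C)[C@H](O[Si](C)(C)C(C)(C)C)C[C@@](C)(CCS(=O)(=O)c2ccccc2)[C@@H]1C(=O)C(C)C
F2 | step 7 | analogue of 17 with a phenylsulfonyl group on C2 (either configuration at C2) | CC[Si](CC)(CC)O[C@@H]2C=C(C)[C@H](O[Si](C)(C)C(C)(C)C)C[C@@]3(C)CC(S(=O)(=O)c4ccccc4)[C@@](O)(C(C)C)[C@H]23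
F3 | step 8 | carboxylic acid corresponding to aldehyde 16 (CO2H on C2, cis to the C3 hydroxyl) | CC[Si](CC)(CC)O[C@@H]2C=C(C)[C@H](O[Si](C)(C)C(C)(C)C)C[C@@]3(C)C[C@H](C(=O)O)[C@@](O)(C(C)C)[C@H]23
F4 | step 5 | (E)-octa-2,7-dienal | C=CCCC/C=C/C=O
F5 | step 5 | (4S,5R,6E)-4-[(4R)-4-{[tert-butyl(dimethyl)silyl]oxy}-5-methylhexa-1,5-dien-2-yl]-5-hydroxy-2-methyldodeca-6,11-dien-3-one | O[C@H](/C=C/CCCC=C)[C@@H](C(=O)C(C)C)C(=C)C[C@@H](O[Si](C)(C)C(C)(C)C)C(C)=C
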